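**Plan**
Cuts: first the CH2–C bond between the central ring B and the acetylfilicinic ring A (o-quinone methide alkylation). Then, together, two bonds of the propanoylfilicinic ring P: C(CH2Ar)–C(OH) next to CMe2, and C(COEt)–C(=O).
These cuts split ring P into a C2 piece (CH2–C=O), held on ring B as a six-membered aryl lactone (a chroman-2-one), and a C4 piece with its side chain: 6-ethyl-3,3-dimethylpyran-2,4-dione, the enol lactone of 2,2-dimethyl-3,5-dioxoheptanoic acid.
Enabling feature: ring P is a cyclic 1,3,5-tricarbonyl, so every ring bond is a Claisen bond. The phenol O of ring B ortho to the bridge CH2 can carry the ring carbonyl lying between C(CH2Ar) and C(COEt) as a lactone. CMe2 bears no H, so the enol O of the later propanoyl C=O can mask and activate the single acyl carbon of the C4 piece.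
Forward: rings B and A come from aromatic starting materials. Both helper lactones open in the step that closes ring P, the only carbocycle made. Debenzylation, Mannich reaction and coupling to ring A follow.
The 8-butanoyl and 6-butanoyl lactone isomers both lead to compound 14, because the lactone O ends as one of the three phenols of ring B.
Stereochemistry: the target has no stereocentre, and the one stereogenic sp3 carbon on the way (C3 of 12) is lost by enolisation.
Key step: step 6

Assumption: the triketone rings are written in the enol tautomer of the given SMILES (fast tautomer equilibria), and 1, 2, 6, 7 and 16 are taken as purchasable.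

Step 1
Reactants: 1 5,7-dihydroxycoumarin; 2 butanoyl chloride
Product: 3 8-butanoyl-5,7-dihydroxy-2H-chromen-2-one
Conditions: AlCl3 (4 equiv), PhNO2/ClCH2CH2Cl, 70 °C; aq. HCl
Reagents that add atoms: none
Why: Friedel–Crafts C-acylation of the phloroglucinol-type ring of 5,7-dihydroxycoumarins with an acid chloride and AlCl3 is well precedented and should go mainly to C8, while any C6 isomer would converge with the main line at 14.

Step 2
Reactants: 3 8-butanoyl-5,7-dihydroxy-2H-chromen-2-one
Product: 4 8-butanoyl-5,7-dihydroxychroman-2-one
Conditions: H2 (3 bar), 10% Pd/C, EtOH, rt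
Reagents that add atoms: none
Why: Catalytic hydrogenation of the coumarin C3=C4 bond is standard and should leave the hindered, chelated aryl ketone untouched under neutral conditions.

Step 3
Reactants: 4 8-butanoyl-5,7-dihydroxychroman-2-one
Product: 5 5,7-bis(benzyloxy)-8-butanoylchroman-2-one
Conditions: BnBr (2.5 equiv), K2CO3 (dry), DMF, 60 °C
Reagents that add atoms: benzyl bromide, BrCc1ccccc1
Why: Williamson etherification of both phenols (the chelated 7-OH needs the warm DMF) under dry carbonate conditions that should not open the lactone, and a base-induced shift of the lactone to the 5-O would be harmless because both isomers give 14.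

Step 4
Reactants: 6 ethyl 2,2-dimethyl-3-oxobutanoate; 7 propanoyl chloride
Product: 9 ethyl 2,2-dimethyl-3,5-dioxoheptanoate, via ketone enolate 8 (not isolated)
Conditions: 6 (2.0 equiv), LiN(iPr)2 (2.0 equiv), THF, −78 °C; 7 (1.0 equiv); aq. HCl
Reagents that add atoms: none
Why: C-acylation of a ketone lithium enolate with an acid chloride is the standard 1,3-diketone synthesis; 6 has only one enolisable position because its other alpha carbon is quaternary, and the second equivalent of enolate takes up the acidic proton of 9.

Step 5
Reactants: 9 ethyl 2,2-dimethyl-3,5-dioxoheptanoate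
Product: 10 6-ethyl-3,3-dimethyl-2H-pyran-2,4(3H)-dione
Conditions: TsOH·H2O (cat.), toluene, reflux, EtOH removed through 4 Å sieves
Reagents that add atoms: none
Why: Acid-catalysed enol lactonisation of a 3,5-dioxo ester (the usual pyranone synthesis) is helped by the gem-dimethyl effect, is driven by removal of ethanol, and must stop at the pyran-2,4-dione stage because C3 is quaternary.

Step 6
Reactants: 5 5,7-bis(benzyloxy)-8-butanoylchroman-2-one; 10 6-ethyl-3,3-dimethyl-2H-pyran-2,4(3H)-dione
Product: 13 2-{[4,6-bis(benzyloxy)-3-butanoyl-2-hydroxyphenyl]methyl}-3,5-dihydroxy-4,4-dimethyl-6-propanoylcyclohexa-2,5-dien-1-one, via lactone enolate 11 (not isolated), via acyl lactone 12 (not isolated)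
Conditions: LiN(SiMe3)2 (2.1 equiv) added over 1 h to 5 + 10 (1.2 equiv), THF, −78 °C; then → rt; aq. HCl
Reagents that add atoms: none
Why: Proposed new method: LiN(SiMe3)2, run slowly into a mixture of 5 and 10 so that it is never in excess, removes the C3–H of the aryl lactone, which the locked E-ester geometry and the aryloxy group should make several pK units more acidic than the CH2 of the twisted di-ortho-substituted butanoyl ketone and than the vinylogous CH2 of 10, while the second equivalent only neutralises the acidic C3–H of 12. Enolate 11 adds to C2 of 10, a vinylogous anhydride carbonyl, and the adduct collapses with loss of a 1,3-diketone enolate, so one crossed Claisen acylation makes the hindered bond between the CH2Ar-bearing carbon and the carbonyl next to CMe2 and uncovers the nucleophile for the second bond. In 12 this diketonate carbon, the later propanoyl-bearing carbon, attacks the lactone carbonyl in a 6-(enolexo)-exo-trig Claisen closure, directly or after E1cB loss of the aryloxide to an acylketene, which closes ring P and frees the phenol of ring B. The closest known reaction types are the Fujimoto–Belleau reaction (a carbanion opens an enol lactone and the chain recloses to a carbocycle), the acylation of lactone enolates by activated esters, and the base-induced Claisen cyclisation of 3,5,7-trioxo esters or their pyranone forms to acylphloroglucinols, and what is new is their coupling in one flask between two lactones. No stereocentre is set, because C3 of 12 ends as an enolised sp2 carbon. The selectivities needed are C2 against C4 and C6 of 10 (a hard lithium enolate at low temperature avoids the soft conjugate position C6, and addition at C4 is reversible), C- against O-closure (enol ester isomers are reopened by the aryloxide, the chelated triketone enolate being the sink) and Claisen against aldol closure (the aldol would use the tertiary C3 and leads to no stable enone).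

Step 7
Reactants: 13 2-{[4,6-bis(benzyloxy)-3-butanoyl-2-hydroxyphenyl]methyl}-3,5-dihydroxy-4,4-dimethyl-6-propanoylcyclohexa-2,5-dien-1-one
Product: 14 2-[(3-butanoyl-2,4,6-trihydroxyphenyl)methyl]-3,5-dihydroxy-4,4-dimethyl-6-propanoylcyclohexa-2,5-dien-1-one
Conditions: H2 (1 bar), 10% Pd/C, EtOAc, rt
Reagents that add atoms: none
Why: Hydrogenolysis of aryl benzyl ethers under neutral conditions should spare the tetrasubstituted enol double bonds, the chelated ketones and the bridge C–C bonds.

Step 8
Reactants: 14 2-[(3-butanoyl-2,4,6-trihydroxyphenyl)methyl]-3,5-dihydroxy-4,4-dimethyl-6-propanoylcyclohexa-2,5-dien-1-one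
Product: 15 2-({3-butanoyl-5-[(dimethylamino)methyl]-2,4,6-trihydroxyphenyl}methyl)-3,5-dihydroxy-4,4-dimethyl-6-propanoylcyclohexa-2,5-dien-1-one
Conditions: aq. CH2O (1.1 equiv), aq. Me2NH (1.1 equiv), EtOH, 0 °C → rt
Reagents that add atoms: formaldehyde, C=O; dimethylamine, CNC
Why: The Mannich aminomethylation has one site only, the activated aromatic CH between two phenols, since ring P has no free ring CH and a secondary amine forms no stable enaminone with the acyl groups.

Step 9
Reactants: 16 2,4,6-trihydroxyacetophenone
Product: 17 2-acetyl-3,5-dihydroxy-4,4-dimethylcyclohexa-2,5-dien-1-one (acetylfilicinic acid)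
Conditions: MeI (2.2 equiv), NaOMe (2.2 equiv), MeOH, 0 °C → rt; aq. HCl
Reagents that add atoms: iodomethane, CI
Why: Dearomatising geminal C-methylation of an acylphloroglucinol with MeI and NaOMe is the classical entry to acylfilicinic acids.

Step 10
Reactants: 15 2-({3-butanoyl-5-[(dimethylamino)methyl]-2,4,6-trihydroxyphenyl}methyl)-3,5-dihydroxy-4,4-dimethyl-6-propanoylcyclohexa-2,5-dien-1-one; 17 acetylfilicinic acid
Product: 19 CNP0315613.0, via quinone methide 18 (not isolated)
Conditions: 17 (1.5 equiv), 1,4-dioxane, 70 °C, N2 stream
Reagents that add atoms: none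
Why: Thermal loss of Me2NH from the phenolic Mannich base gives o-quinone methide 18, which the soft carbon nucleophile 17 captures at its only free ring CH in a Michael addition with rearomatisation, the established route to unsymmetrical methylene-bridged phloroglucinols.

**Compound list**
1 | 5,7-dihydroxy-2H-chromen-2-one (5,7-dihydroxycoumarin) | O=C1C=Cc2c(O)cc(O)cc2O1 | starting material
2 | butanoyl chloride | CCCC(=O)Cl | starting material
3 | 8-butanoyl-5,7-dihydroxy-2H-chromen-2-one | CCCC(=O)c1c(O)cc(O)c2C=CC(=O)Oc12 | intermediate
4 | 8-butanoyl-5,7-dihydroxychroman-2-one | CCCC(=O)c1c(O)cc(O)c2CCC(=O)Oc12 | intermediate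
5 | 5,7-bis(benzyloxy)-8-butanoylchroman-2-one | CCCC(=O)c1c(OCc3ccccc3)cc(OCc3ccccc3)c2CCC(=O)Oc12 | intermediate
6 | ethyl 2,2-dimethyl-3-oxobutanoate | CCOC(=O)C(C)(C)C(C)=O | starting material
7 | propanoyl chloride | CCC(=O)Cl | starting material
8 | lithium enolate of 6 (at the acetyl CH3) | [Li+].CCOC(=O)C(C)(C)C([O-])=C | intermediate
9 | ethyl 2,2-dimethyl-3,5-dioxoheptanoate | CCOC(=O)C(C)(C)C(=O)CC(=O)CC | intermediate
10 | 6-ethyl-3,3-dimethyl-2H-pyran-2,4(3H)-dione | CCC1=CC(=O)C(C)(C)C(=O)O1 | intermediate
11 | lithium enolate of 5 (at lactone C3) | [Li+].CCCC(=O)c1c(OCc3ccccc3)cc(OCc3ccccc3)c2CC=C([O-])Oc12 | intermediate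
12 | 5,7-bis(benzyloxy)-8-butanoyl-3-(2,2-dimethyl-3,5-dioxoheptanoyl)chroman-2-one (formed as its lithium enolate, drawn neutral, C3 configurationally labile) | CCCC(=O)c1c(OCc3ccccc3)cc(OCc3ccccc3)c2CC(C(=O)C(C)(C)C(=O)CC(=O)CC)C(=O)Oc12 | intermediate
13 | 2-{[4,6-bis(benzyloxy)-3-butanoyl-2-hydroxyphenyl]methyl}-3,5-dihydroxy-4,4-dimethyl-6-propanoylcyclohexa-2,5-dien-1-one | CCCC(=O)c1c(O)c(CC2=C(O)C(C)(C)C(O)=C(C(=O)CC)C2=O)c(OCc2ccccc2)cc1OCc1ccccc1 | intermediate
14 | 2-[(3-butanoyl-2,4,6-trihydroxyphenyl)methyl]-3,5-dihydroxy-4,4-dimethyl-6-propanoylcyclohexa-2,5-dien-1-one | CCCC(=O)c1c(O)cc(O)c(CC2=C(O)C(C)(C)C(O)=C(C(=O)CC)C2=O)c1O | intermediate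
15 | 2-({3-butanoyl-5-[(dimethylamino)methyl]-2,4,6-trihydroxyphenyl}methyl)-3,5-dihydroxy-4,4-dimethyl-6-propanoylcyclohexa-2,5-dien-1-one | CCCC(=O)c1c(O)c(CN(C)C)c(O)c(CC2=C(O)C(C)(C)C(O)=C(C(=O)CC)C2=O)c1O | intermediate
16 | 1-(2,4,6-trihydroxyphenyl)ethan-1-one (2,4,6-trihydroxyacetophenone) | CC(=O)c1c(O)cc(O)cc1O | starting material
17 | 2-acetyl-3,5-dihydroxy-4,4-dimethylcyclohexa-2,5-dien-1-one (acetylfilicinic acid) | CC(=O)C1=C(O)C(C)(C)C(O)=CC1=O | intermediate
18 | o-quinone methide of ring B formed from 15 by loss of Me2NH | C=C1C(=O)C(C(=O)CCC)=C(O)C(CC2=C(O)C(C)(C)C(O)=C(C(=O)CC)C2=O)=C1O | intermediate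
19 | 2-acetyl-6-({3-butanoyl-5-[(2,4-dihydroxy-3,3-dimethyl-6-oxo-5-propanoylcyclohexa-1,4-dien-1-yl)methyl]-2,4,6-trihydroxyphenyl}methyl)-3,5-dihydroxy-4,4-dimethylcyclohexa-2,5-dien-1-one (CNP0315613.0) | CCCC(=O)c1c(O)c(CC2=C(O)C(C)(C)C(O)=C(C(C)=O)C2=O)c(O)c(CC2=C(O)C(C)(C)C(O)=C(C(=O)CC)C2=O)c1O | target

**Step count**
Total steps: 10. Longest linear sequence: 7 (steps 1, 2, 3, 6, 7, 8, 10).

**Steps most likely to fail**

Step 6.
- What may go wrong: the enolate may attack the conjugate position of the pyrandione. A proton may pass from the ethyl group of the pyrandione to the enolate. The cascade may stall after the first acylation.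
- Fallback (known chemistry): it sets out from 2 and comes back at 14.
- Butanoyl chloride 2 acylates phloroglucinol (AlCl3, Friedel–Crafts) to 1-(2,4,6-trihydroxyphenyl)butan-1-one F1.
- One equivalent each of formaldehyde and dimethylamine converts F1 into the mono-Mannich base 1-{3-[(dimethylamino)methyl]-2,4,6-trihydroxyphenyl}butan-1-one F2.
- In parallel, 7 acylates phloroglucinol to 1-(2,4,6-trihydroxyphenyl)propan-1-one F3. Geminal C-methylation of F3 (MeI, NaOMe, as in step 9) gives 3,5-dihydroxy-4,4-dimethyl-2-propanoylcyclohexa-2,5-dien-1-one F4.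
- Warming F2 with F4 releases the o-quinone methide F5, which F4 captures at its free ring CH to give 14.
- Ring P then stems from an aromatic ring instead of being closed. The price is a statistical mono-functionalisation of F1.

Step 10.
- What may go wrong: base- or heat-induced retro-Michael loss of ring P from ring B may compete with loss of the amine, so that the two filicinic units exchange places or double up.
- Fallback: it sets out from 17 (used together with 14) and comes back at 19.
- 17 is aminomethylated (CH2O, Me2NH) to 2-acetyl-6-[(dimethylamino)methyl]-3,5-dihydroxy-4,4-dimethylcyclohexa-2,5-dien-1-one F6.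
- In AcOH/NaOAc at 40 °C, F6 loses the amine to give the methylidene triketone F7. The free aromatic CH of 14 adds to F7 in a Friedel–Crafts-type Michael addition.
- The roles of the partners are exchanged. Ring B never passes through a quinone methide, and the weakly acidic medium should slow the exchange.

Step 5.
- What may go wrong: the equilibrium between ester and enol lactone may be unfavourable, or the product may reopen through traces of ethanol or water.
- Fallback: it sets out from 9 and comes back at 10.
- Saponification (KOH, aq. EtOH, rt, the diketone being protected as its enolate) gives 2,2-dimethyl-3,5-dioxoheptanoic acid F8, kept cold against decarboxylation.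
- F8 is cyclodehydrated with trifluoroacetic anhydride in CH2Cl2 at 0 °C. The ring closure then starts from an activated acid and is no longer an equilibrium.

Further compounds
F1 | step 6 | 1-(2,4,6-trihydroxyphenyl)butan-1-one | CCCC(=O)c1c(O)cc(O)cc1O
F2 | step 6 | 1-{3-[(dimethylamino)methyl]-2,4,6-trihydroxyphenyl}butan-1-one | CCCC(=O)c1c(O)cc(O)c(CN(C)C)c1O
F3 | step 6 | 1-(2,4,6-trihydroxyphenyl)propan-1-one | CCC(=O)c1c(O)cc(O)cc1O
F4 | step 6 | 3,5-dihydroxy-4,4-dimethyl-2-propanoylcyclohexa-2,5-dien-1-one | CCC(=O)C1=C(O)C(C)(C)C(O)=CC1=O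
F5 | step 6 | 2-butanoyl-3,5-dihydroxy-6-methylidenecyclohexa-2,4-dien-1-one (o-quinone methide from F2) | C=C1C(=O)C(C(=O)CCC)=C(O)C=C1O
F6 | step 10 | 2-acetyl-6-[(dimethylamino)methyl]-3,5-dihydroxy-4,4-dimethylcyclohexa-2,5-dien-1-one | CC(=O)C1=C(O)C(C)(C)C(O)=C(CN(C)C)C1=O
F7 | step 10 | 4-acetyl-5-hydroxy-6,6-dimethyl-2-methylidenecyclohex-4-ene-1,3-dione | C=C1C(=O)C(C)(C)C(O)=C(C(C)=O)C1=O
F8 | step 5 | 2,2-dimethyl-3,5-dioxoheptanoic acid | CCC(=O)CC(=O)C(C)(C)C(=O)O
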